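**Retrosynthetic overview**
1. The strategy rests on the butenolide ring O–C10–C11=C12–C20(=O). It is the oxidised form of a 2,4-bridged furan whose free α-carbon is C20, and the other two alkenes (C2=C3 with no allylic hydrogen, C6=C7 disubstituted) are slow towards singlet oxygen. The butenolide is therefore unmasked last, from a C20-silylated furanophane, and C10 is then set by reduction directed by the C8 hydroxyl.
2. The 14-membered carbocycle (C1–C14) is closed just before that by ring-closing metathesis at C6=C7 (allyl on C4, vinyl carbinol on C8).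
3. C2=C3 comes from a Julia–Kocienski olefination (C2 aldehyde and C3 sulfone). C9–C10 and C13–C14 come from epoxide openings by the lithiated furan and by a 3-furylmethyl Grignard reagent. Silicon enters at C20 by directed lithiation of 3-furanmethanol.
4. Stereocentres: C1 from Sharpless epoxidation of 2-isopropylallyl alcohol, C4 from (S)-2-methylglycidol, C8 from (R)-2-methylglycidol.
5. Ring order: furan (purchased), then carbocycle (step 18), then butenolide (steps 19 and 20).

Key step: step 19

Remark: atoms are numbered C1–C14 around the carbocycle with C20 the lactone carbonyl; both antipodes of 2-methylglycidol are taken as commercial, and the C1 and C4 hydroxyls are carried as triethylsilyl ethers through the key step because fluoride or acid would endanger the furyl C–Si bond.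

**Route**

Step 1
Reactants: 1 3-methylbutanal
Product: 2 3-methyl-2-methylidenebutanal
Conditions: 37% aq. CH2O, pyrrolidine (10 mol %), propionic acid (10 mol %), i-PrOH, 45 °C
Reagents that add atoms: formaldehyde C=O
Why: Amine-catalysed Mannich condensation with formaldehyde followed by elimination of the amine (α-methylenation of an α-unbranched aldehyde) installs the methylidene carbon that becomes C14.

Step 2
Reactants: 2 3-methyl-2-methylidenebutanal
Product: 3 3-methyl-2-methylidenebutan-1-ol
Conditions: NaBH4, CeCl3·7H2O, MeOH, 0 °C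
Reagents that add atoms: none
Why: Luche reduction adds hydride 1,2 to the enal, so the unhindered methylidene acceptor is not reduced in a conjugate sense.

Step 3
Reactants: 3 3-methyl-2-methylidenebutan-1-ol
Product: 4 [(2S)-2-(propan-2-yl)oxiran-2-yl]methanol
Conditions: Ti(OiPr)4 (10 mol %), L-(+)-diisopropyl tartrate (12 mol %), t-BuOOH, 4 Å MS, CH2Cl2, −25 °C
Reagents that add atoms: tert-butyl hydroperoxide CC(C)(C)OO
Why: Sharpless asymmetric epoxidation of the 2-substituted allylic alcohol; with the L-(+)-tartrate ligand oxygen is delivered to the face that gives the 2S epoxide (the same sense that turns methallyl alcohol into (S)-2-methylglycidol), and this quaternary carbon becomes C1.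

Step 4
Reactants: 5 3-furanmethanol
Product: 8 [2-(trimethylsilyl)furan-3-yl]methanol, via dilithiated furanmethanol 6 (not isolated), via C,O-bis(trimethylsilyl) furan 7 (not isolated)
Conditions: n-BuLi (2.2 equiv), TMEDA, THF, −78 → 0 °C; Me3SiCl (2.4 equiv), −78 °C → rt; then K2CO3 (cat.), MeOH, rt
Reagents that add atoms: chlorotrimethylsilane C[Si](C)(C)Cl
Why: Alkoxide-directed ortho-lithiation takes place at furan C2, which is both α to the ring oxygen and adjacent to the CH2OLi group, so silicon is placed on the future C20 only; mild methanolysis then cleaves the O–Si but not the C–Si bond.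

Step 5
Reactants: 8 [2-(trimethylsilyl)furan-3-yl]methanol
Product: 10 3-(chloromethyl)-2-(trimethylsilyl)furan, via furylmethyl mesylate 9 (not isolated)
Conditions: MsCl, Et3N, LiCl, THF/DMF, 0 °C → rt
Reagents that add atoms: lithium chloride [Li+].[Cl-]
Why: Mesylation and in situ SN2 displacement by chloride at the furylmethyl carbon proceed under basic conditions that leave the acid-labile furyl–silicon bond alone.

Step 6
Reactants: 10 3-(chloromethyl)-2-(trimethylsilyl)furan, 4 [(2S)-2-(propan-2-yl)oxiran-2-yl]methanol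
Product: 12 (2S)-2-(propan-2-yl)-4-[2-(trimethylsilyl)furan-3-yl]butane-1,2-diol, via furylmethyl Grignard reagent 11 (not isolated)
Conditions: 10 (2.4 equiv), Mg, THF, 0 °C → rt; then 4 (1 equiv), CuI (10 mol %), THF, −30 → 0 °C; aq. NH4Cl
Reagents that add atoms: none
Why: Copper-catalysed SN2 opening of the 2,2-disubstituted epoxide at its CH2 terminus by the 3-furylmethyl Grignard reagent forms C13–C14; one equivalent of 11 is spent on the hydroxyl, no bond to the quaternary centre is broken (the alkoxide–epoxide Payne shift of this glycidol is degenerate), and the C20 silyl group blocks reaction through the furan 2-position.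

Step 7
Reactants: 12 (2S)-2-(propan-2-yl)-4-[2-(trimethylsilyl)furan-3-yl]butane-1,2-diol
Product: 13 1,2-bis(triethylsilyl) ether of 12
Conditions: Et3SiOTf (2.6 equiv), 2,6-lutidine, CH2Cl2, −78 → 0 °C
Reagents that add atoms: triethylsilyl trifluoromethanesulfonate CC[Si](CC)(CC)OS(=O)(=O)C(F)(F)F
Why: Silyl triflate and a hindered pyridine base silylate both the primary and the hindered tertiary hydroxyl (silyl ether formation), which keeps the C1 oxygen from α-ketol chemistry in the aldehyde to come.

Step 8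
Reactants: 13 1,2-bis(triethylsilyl) ether of 12
Product: 14 (2S)-3-methyl-2-[(triethylsilyl)oxy]-2-{2-[2-(trimethylsilyl)furan-3-yl]ethyl}butanal
Conditions: (COCl)2, DMSO, CH2Cl2, −78 → −40 °C; Et3N, −78 → 0 °C
Reagents that add atoms: none
Why: Under Swern conditions the chlorosulfonium salt cleaves a primary triethylsilyl ether and oxidises it directly to the aldehyde while the tertiary silyl ether survives; C1 bears no hydrogen, so the C2 aldehyde cannot epimerise or enolise.

Step 9
Reactants: 15 [(2S)-2-methyloxiran-2-yl]methanol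
Product: 16 (2R)-2-methylpent-4-ene-1,2-diol
Conditions: CH2=CHMgBr (3 equiv), CuI (10 mol %), THF, −30 → 0 °C; aq. NH4Cl
Reagents that add atoms: vinylmagnesium bromide C=C[Mg]Br
Why: Copper-catalysed Grignard opening of the epoxide at its unsubstituted carbon makes C5 and adds the vinyl group (C6 and the carbon later lost in metathesis); the quaternary centre is untouched and only its descriptor changes, giving the C4 configuration.

Step 10
Reactants: 16 (2R)-2-methylpent-4-ene-1,2-diol
Product: 17 (2R)-2-hydroxy-2-methylpent-4-en-1-yl 4-methylbenzenesulfonate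
Conditions: TsCl (1.05 equiv), Et3N, Bu2SnO (2 mol %), CH2Cl2, 0 °C → rt
Reagents that add atoms: 4-toluenesulfonyl chloride Cc1ccc(cc1)S(=O)(=O)Cl
Why: Tin-acetal-catalysed sulfonylation is selective for the primary hydroxyl of the 1,2-diol, the tertiary one being inert.

Step 11
Reactants: 17 (2R)-2-hydroxy-2-methylpent-4-en-1-yl 4-methylbenzenesulfonate
Product: 19 (2R)-2-methyl-1-[(1-phenyl-1H-tetrazol-5-yl)sulfanyl]pent-4-en-2-ol, via allyl methyl oxirane 18 (not isolated)
Conditions: 1-phenyl-1H-tetrazole-5-thiol, K2CO3, DMF, 50 °C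
Reagents that add atoms: 1-phenyl-1H-tetrazole-5-thiol Sc1nnnn1-c1ccccc1
Why: Under carbonate the tertiary alkoxide closes to the epoxide (Williamson-type 3-exo-tet), which the tetrazolyl thiolate reopens by SN2 at the CH2 carbon (C3); both events happen at the primary carbon, so C4 is preserved.

Step 12
Reactants: 19 (2R)-2-methyl-1-[(1-phenyl-1H-tetrazol-5-yl)sulfanyl]pent-4-en-2-ol
Product: 20 (2R)-2-methyl-1-[(1-phenyl-1H-tetrazol-5-yl)sulfonyl]pent-4-en-2-ol
Conditions: (NH4)6Mo7O24·4H2O (10 mol %), 30% H2O2, EtOH, 0 °C → rt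
Reagents that add atoms: hydrogen peroxide OO
Why: Molybdate-catalysed hydrogen peroxide oxidation takes the sulfide to the sulfone without touching the terminal alkene, and it is done here so that no furan ever meets an oxidant.

Step 13
Reactants: 20 (2R)-2-methyl-1-[(1-phenyl-1H-tetrazol-5-yl)sulfonyl]pent-4-en-2-ol
Product: 21 5-{[(2R)-2-methyl-2-[(triethylsilyl)oxy]pent-4-en-1-yl]sulfonyl}-1-phenyl-1H-tetrazole
Conditions: Et3SiOTf, 2,6-lutidine, CH2Cl2, −78 → 0 °C
Reagents that add atoms: triethylsilyl trifluoromethanesulfonate CC[Si](CC)(CC)OS(=O)(=O)C(F)(F)F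
Why: Silylation of the tertiary β-hydroxyl (silyl triflate, hindered base) prevents Smiles-type collapse or retro-aldol-type fragmentation of a free β-alkoxide when the sulfone is metalated.

Step 14
Reactants: 14 (2S)-3-methyl-2-[(triethylsilyl)oxy]-2-{2-[2-(trimethylsilyl)furan-3-yl]ethyl}butanal, 21 5-{[(2R)-2-methyl-2-[(triethylsilyl)oxy]pent-4-en-1-yl]sulfonyl}-1-phenyl-1H-tetrazole
Product: 22 3-{(3S,4E,6R)-6-methyl-3-(propan-2-yl)-3,6-bis[(triethylsilyl)oxy]nona-4,8-dien-1-yl}-2-(trimethylsilyl)furan
Conditions: KN(SiMe3)2 (1.2 equiv) added to 14 and 21 (1.3 equiv), DME, −78 °C → rt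
Reagents that add atoms: none
Why: Julia–Kocienski olefination: the metalated phenyltetrazolyl sulfone adds to the non-enolisable C2 aldehyde, and Smiles rearrangement with anti elimination of SO2 and tetrazolonate gives the C2=C3 alkene, for which the E geometry is expected because both olefin carbons carry fully substituted neighbours; base is added to the mixture of both partners so that the carbanion is trapped before it can expel silanolate.

Step 15
Reactants: 23 [(2R)-2-methyloxiran-2-yl]methanol
Product: 24 [(2S)-2-methyloxiran-2-yl]methyl 4-methylbenzenesulfonate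
Conditions: TsCl, Et3N, DMAP (cat.), CH2Cl2, 0 °C
Reagents that add atoms: 4-toluenesulfonyl chloride Cc1ccc(cc1)S(=O)(=O)Cl
Why: Sulfonylation of the primary alcohol turns the glycidol into a 1,2-biselectrophile; the stereocentre is untouched and its descriptor changes from R to S only through the ranking rules.

Step 16
Reactants: 22 3-{(3S,4E,6R)-6-methyl-3-(propan-2-yl)-3,6-bis[(triethylsilyl)oxy]nona-4,8-dien-1-yl}-2-(trimethylsilyl)furan, 24 [(2S)-2-methyloxiran-2-yl]methyl 4-methylbenzenesulfonate
Product: 27 epoxide: 22 carrying a [(2S)-2-methyloxiran-2-yl]methyl group on furan C5 (C10), via 5-lithiofuran 25 (not isolated), via hydroxy tosylate 26 (not isolated)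
Conditions: n-BuLi (1.1 equiv), THF, −78 → 0 °C; 24, BF3·OEt2, −78 °C; then K2CO3, MeOH, rt
Reagents that add atoms: none
Why: The only remaining furan α-hydrogen (C10) is removed by n-BuLi, the furyllithium opens the BF3-activated epoxide of 24 at its CH2 carbon to form C9–C10 (organolithium–BF3 epoxide opening, faster than displacement of the neopentyl-type tosylate), and carbonate then closes the tertiary alkoxide onto CH2OTs to give the C7–C8 epoxide with C8 configured as in (R)-2-methylglycidol.

Step 17
Reactants: 27 epoxide: 22 carrying a [(2S)-2-methyloxiran-2-yl]methyl group on furan C5 (C10)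
Product: 28 tertiary allylic alcohol: 22 carrying a (2S)-2-hydroxy-2-methylbut-3-en-1-yl group on furan C5 (C10)
Conditions: Me3SI (6 equiv), n-BuLi (5.5 equiv), THF, −10 °C → rt
Reagents that add atoms: trimethylsulfonium iodide C[S+](C)C.[I-]
Why: Dimethylsulfonium methylide opens the terminal epoxide at C7, and the β-alkoxy sulfonium salt so formed eliminates dimethyl sulfide through its own ylide (one-carbon homologation of an epoxide to an allylic alcohol), which gives the tertiary C8 vinyl carbinol without any protecting group.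

Step 18
Reactants: 28 tertiary allylic alcohol: 22 carrying a (2S)-2-hydroxy-2-methylbut-3-en-1-yl group on furan C5 (C10)
Product: 29 (1S,4R,8S,2E,6E)-2,4-bridged C20-trimethylsilyl furanophane with OSiEt3 on C1 and C4 and free OH on C8
Conditions: second-generation Grubbs catalyst RuCl2(=CHPh)(PCy3)(H2IMes) (10 mol %), toluene (1 mM), 80 °C
Reagents that add atoms: none
Why: Ring-closing metathesis: the catalyst should load on the unhindered allyl terminus and close onto the C8 vinyl group, helped by the free allylic hydroxyl, to form the 14-membered carbocycle; the fully substituted allylic carbon C8 should favour the E olefin, and the C2=C3 alkene between two quaternary carbons is too hindered to take part.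

Step 19
Reactants: 29 (1S,4R,8S,2E,6E)-2,4-bridged C20-trimethylsilyl furanophane with OSiEt3 on C1 and C4 and free OH on C8
Product: 32 C10-hydroxybutenolide bis(triethylsilyl) ether (C10 epimers), via furan endoperoxide 30 (not isolated), via silyl keto ester 31 (not isolated)
Conditions: O2, rose bengal disodium salt (C20H2Cl4I4Na2O5, cat.), visible light, CH2Cl2/MeOH (9:1), −78 °C; then warm to rt
Reagents that add atoms: dioxygen O=O
Why: Sensitised singlet oxygen adds in a concerted (4+2) fashion across C10 and C20 of the electron-rich silylfuran to give the 2,5-endoperoxide 30. The trimethylsilyl group then shifts from C20 to the adjacent peroxide oxygen with O–O cleavage, a Baeyer–Villiger-like 1,2-migration, so that C20 alone ends as a carboxyl carbon (silyl ester 31) and C10 as a ketone; this is the known regiospecific photooxygenation of 2-trialkylsilylfurans to γ-hydroxybutenolides. Methanolysis of the silyl ester frees the Z keto acid, whose carboxyl oxygen adds to the C10 ketone in a 5-exo-trig closure that forms the butenolide ring as its lactol (the C20 carbonyl and the C10–O bond). The new C10 centre is a hemiketal and is left uncontrolled, since its epimers interconvert through the open keto acid. Regiocontrol of the carbonyl is secured by silicon on C20, and chemoselectivity by the much higher rate of the furan over the two disubstituted alkenes: C2=C3 has no allylic hydrogen and C6=C7 is a poor ene partner. The silyl ethers on the C1 and C4 oxygens and the free C8 hydroxyl are spectators.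

Step 20
Reactants: 32 C10-hydroxybutenolide bis(triethylsilyl) ether (C10 epimers)
Product: 35 (10R)-butenolide bis(triethylsilyl) ether, via open keto acid 33 (not isolated), via hydroxy acid 34 (not isolated)
Conditions: Et2BOMe (2.5 equiv), THF/MeOH (4:1), −78 °C; NaBH4, −78 → −40 °C; AcOH, MeOH co-evaporation; then PPTS (cat.), CH2Cl2, rt
Reagents that add atoms: none
Why: Narasaka–Prasad reduction: the lactol opens to the keto acid, whose C10 ketone and C8 hydroxyl form a six-membered diethylboron chelate that should take hydride on the face giving the 8,10-syn diol (C7 and C11, both ring members, pseudo-equatorial), which corresponds to 10R; on mild acid treatment the Z hydroxy acid lactonises to the butenolide.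

Step 21
Reactants: 35 (10R)-butenolide bis(triethylsilyl) ether
Product: 36 target, (1S,4R,8S,10R,2E,6E)-triol butenolide (CHEBI:68873)
Conditions: HF·pyridine, pyridine, THF, 0 °C → rt
Reagents that add atoms: none
Why: Buffered hydrogen fluoride cleaves the two tertiary triethylsilyl ethers (Si–F bond formation) under conditions too mild to ionise the tertiary allylic alcohols or to epimerise C10.

**Compound list**
1 | 3-methylbutanal | CC(C)CC=O | starting material
2 | 3-methyl-2-methylidenebutanal | CC(C)C(=C)C=O | intermediate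
3 | 3-methyl-2-methylidenebutan-1-ol | CC(C)C(=C)CO | intermediate
4 | [(2S)-2-(propan-2-yl)oxiran-2-yl]methanol | OC[C@]1(C(C)C)OC1 | intermediate
5 | 3-furanmethanol | OCc1ccoc1 | starting material
6 | 2-lithio-3-(lithiooxymethyl)furan | [Li]OCc1ccoc1[Li] | intermediate
7 | trimethyl{3-[(trimethylsilyloxy)methyl]furan-2-yl}silane | C[Si](C)(C)OCc1ccoc1[Si](C)(C)C | intermediate
8 | [2-(trimethylsilyl)furan-3-yl]methanol | OCc1ccoc1[Si](C)(C)C | intermediate
9 | [2-(trimethylsilyl)furan-3-yl]methyl methanesulfonate | CS(=O)(=O)OCc1ccoc1[Si](C)(C)C | intermediate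
10 | 3-(chloromethyl)-2-(trimethylsilyl)furan | ClCc1ccoc1[Si](C)(C)C | intermediate
11 | {[2-(trimethylsilyl)furan-3-yl]methyl}magnesium chloride | Cl[Mg]Cc1ccoc1[Si](C)(C)C | intermediate
12 | (2S)-2-(propan-2-yl)-4-[2-(trimethylsilyl)furan-3-yl]butane-1,2-diol | OC[C@](CCc1ccoc1[Si](C)(C)C)(C(C)C)O | intermediate
13 | (2S)-2-(propan-2-yl)-1,2-bis[(triethylsilyl)oxy]-4-[2-(trimethylsilyl)furan-3-yl]butane | CC[Si](CC)(CC)OC[C@](CCc1ccoc1[Si](C)(C)C)(C(C)C)O[Si](CC)(CC)CC | intermediate
14 | (2S)-3-methyl-2-[(triethylsilyl)oxy]-2-{2-[2-(trimethylsilyl)furan-3-yl]ethyl}butanal (C2 aldehyde) | O=C[C@](CCc1ccoc1[Si](C)(C)C)(C(C)C)O[Si](CC)(CC)CC | intermediate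
15 | [(2S)-2-methyloxiran-2-yl]methanol, (S)-2-methylglycidol | OC[C@]1(C)OC1 | starting material
16 | (2R)-2-methylpent-4-ene-1,2-diol | OC[C@](CC=C)(C)O | intermediate
17 | (2R)-2-hydroxy-2-methylpent-4-en-1-yl 4-methylbenzenesulfonate | Cc1ccc(cc1)S(=O)(=O)OC[C@](CC=C)(C)O | intermediate
18 | (2R)-2-methyl-2-(prop-2-en-1-yl)oxirane | C1[C@](CC=C)(C)O1 | intermediate
19 | (2R)-2-methyl-1-[(1-phenyl-1H-tetrazol-5-yl)sulfanyl]pent-4-en-2-ol | c1ccc(cc1)-n1nnnc1SC[C@](CC=C)(C)O | intermediate
20 | (2R)-2-methyl-1-[(1-phenyl-1H-tetrazol-5-yl)sulfonyl]pent-4-en-2-ol | c1ccc(cc1)-n1nnnc1S(=O)(=O)C[C@](CC=C)(C)O | intermediate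
21 | 5-{[(2R)-2-methyl-2-[(triethylsilyl)oxy]pent-4-en-1-yl]sulfonyl}-1-phenyl-1H-tetrazole (C3 sulfone) | c1ccc(cc1)-n1nnnc1S(=O)(=O)C[C@](CC=C)(C)O[Si](CC)(CC)CC | intermediate
22 | 3-{(3S,4E,6R)-6-methyl-3-(propan-2-yl)-3,6-bis[(triethylsilyl)oxy]nona-4,8-dien-1-yl}-2-(trimethylsilyl)furan | CC(C)[C@](CCc1ccoc1[Si](C)(C)C)(O[Si](CC)(CC)CC)/C=C/[C@](C)(O[Si](CC)(CC)CC)CC=C | intermediate
23 | [(2R)-2-methyloxiran-2-yl]methanol, (R)-2-methylglycidol | OC[C@@]1(C)OC1 | starting material
24 | [(2S)-2-methyloxiran-2-yl]methyl 4-methylbenzenesulfonate | Cc1ccc(cc1)S(=O)(=O)OC[C@@]1(C)OC1 | intermediate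
25 | 5-lithio derivative of 22 (lithium on furan C5, the future C10) | CC(C)[C@](CCc1cc([Li])oc1[Si](C)(C)C)(O[Si](CC)(CC)CC)/C=C/[C@](C)(O[Si](CC)(CC)CC)CC=C | intermediate
26 | 22 carrying on furan C5 a (2S)-2-hydroxy-2-methyl-3-(tosyloxy)propyl group | CC(C)[C@](CCc1cc(C[C@](C)(O)COS(=O)(=O)c2ccc(C)cc2)oc1[Si](C)(C)C)(O[Si](CC)(CC)CC)/C=C/[C@](C)(O[Si](CC)(CC)CC)CC=C | intermediate
27 | 22 carrying on furan C5 a [(2S)-2-methyloxiran-2-yl]methyl group (C7–C8 epoxide) | CC(C)[C@](CCc1cc(C[C@]2(C)OC2)oc1[Si](C)(C)C)(O[Si](CC)(CC)CC)/C=C/[C@](C)(O[Si](CC)(CC)CC)CC=C | intermediate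
28 | 22 carrying on furan C5 a (2S)-2-hydroxy-2-methylbut-3-en-1-yl group (C8 vinyl carbinol) | CC(C)[C@](CCc1cc(C[C@](C)(O)C=C)oc1[Si](C)(C)C)(O[Si](CC)(CC)CC)/C=C/[C@](C)(O[Si](CC)(CC)CC)CC=C | intermediate
29 | (1S,4R,8S,2E,6E)-2,4-bridged furanophane: carbocycle C1–C14 spanned by the furan C10/C11/C12/C20/O, SiMe3 on C20, OSiEt3 on C1 and C4, OH on C8 (key-step precursor) | CC(C)[C@]1(O[Si](CC)(CC)CC)/C=C/[C@](C)(O[Si](CC)(CC)CC)C/C=C/[C@@](C)(O)Cc2cc(CC1)c([Si](C)(C)C)o2 | intermediate
30 | 2,5-endoperoxide of 29 (O–O bridge from C10 to C20) | CC(C)[C@]1(O[Si](CC)(CC)CC)/C=C/[C@](C)(O[Si](CC)(CC)CC)C/C=C/[C@@](C)(O)CC23C=C(CC1)C([Si](C)(C)C)(OO2)O3 | intermediate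
31 | trimethylsilyl ester of the Z keto acid (C10 ketone, C11=C12, C20 CO2SiMe3) | CC(C)[C@]1(O[Si](CC)(CC)CC)/C=C/[C@](C)(O[Si](CC)(CC)CC)C/C=C/[C@@](C)(O)CC(=O)/C=C(/CC1)C(=O)O[Si](C)(C)C | intermediate
32 | C10-hydroxybutenolide, OSiEt3 on C1 and C4, C10 epimers (key-step product) | CC(C)[C@]1(O[Si](CC)(CC)CC)/C=C/[C@](C)(O[Si](CC)(CC)CC)C/C=C/[C@@](C)(O)CC2(O)C=C(CC1)C(=O)O2 | intermediate
33 | open Z 4-oxo-2-enoic acid form of 32 | CC(C)[C@]1(O[Si](CC)(CC)CC)/C=C/[C@](C)(O[Si](CC)(CC)CC)C/C=C/[C@@](C)(O)CC(=O)/C=C(/CC1)C(=O)O | intermediate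
34 | (10R)-hydroxy Z-enoic acid | CC(C)[C@]1(O[Si](CC)(CC)CC)/C=C/[C@](C)(O[Si](CC)(CC)CC)C/C=C/[C@@](C)(O)C[C@@H](O)/C=C(/CC1)C(=O)O | intermediate
35 | (10R)-butenolide, OSiEt3 on C1 and C4 | CC(C)[C@]1(O[Si](CC)(CC)CC)/C=C/[C@](C)(O[Si](CC)(CC)CC)C/C=C/[C@@](C)(O)C[C@@H]2C=C(CC1)C(=O)O2 | intermediate
36 | CHEBI:68873, (1S,4R,8S,10R,2E,6E)-triol butenolide | CC(C)[C@]1(O)/C=C/[C@](C)(O)C/C=C/[C@@](C)(O)C[C@@H]2C=C(CC1)C(=O)O2 | target

**Step count and risks**
Total: 21 steps. Longest linear sequence: 13 steps (steps 1–3, 6–8, 14, 16–21, from 3-methylbutanal).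

Step 14 (Julia–Kocienski coupling). Addition of the neopentyl-type sulfonyl carbanion to the α-quaternary aldehyde may be slower than β-elimination of silanolate from the metalated sulfone or its self-condensation. The fallback sets out from 14 and comes back at 22; it makes steps 9–13 unnecessary. Homologation of 14 with the Ohira–Bestmann reagent (K2CO3, MeOH) gives the terminal alkyne F1. Deprotonation (n-BuLi, THF, −78 °C) gives the lithium acetylide F2, which is acylated with N-methoxy-N-methylacetamide to the methyl ynone F3. Reagent-controlled asymmetric allylboration of the ketone (allylB(pin), 3,3'-dibromo-BINOL catalyst, antipode chosen for 4R) gives the tertiary propargylic alcohol F4. Hydroxyl-directed trans-hydroalumination with NaAlH2(OCH2CH2OMe)2 gives the E allylic alcohol F5, and silylation (Et3SiOTf, 2,6-lutidine) gives 22.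

Step 18 (ring-closing metathesis). Intermolecular metathesis at the unhindered allyl terminus may outrun ring closure onto the hindered C8 vinyl group, or the ring may close with the wrong olefin geometry. The fallback sets out from 13 and comes back at 29; it fixes C6=C7 by an intermolecular cross-metathesis and closes the ring by olefination at C2=C3. Lithiation of 13 (n-BuLi) gives the 5-lithiofuran F6, which with 24 and BF3·OEt2 gives the hydroxy tosylate F7; K2CO3 in MeOH closes it to the epoxide F8. Trimethylsulfonium iodide and n-BuLi give the vinyl carbinol F9. Cross-metathesis of F9 with sulfone 21 (second-generation Hoveyda–Grubbs catalyst RuCl2(=CH-C6H4-2-OiPr)(H2IMes), CH2Cl2, 40 °C) gives the E olefin sulfone F10. Selective cleavage of the primary silyl ether (PPTS, MeOH, 0 °C) gives the primary alcohol F11, and Dess–Martin periodinane gives the aldehyde F12. Intramolecular Julia–Kocienski olefination (KN(SiMe3)2, DME, high dilution) then gives 29.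

Step 20 (directed reduction). Hydride delivery may show poor facial selectivity because the tertiary C8 carbinol gives a weakly biased boron chelate, or the open β-hydroxy ketone may undergo retro-aldol cleavage. The fallback sets out from 32 and comes back at 35. Esterification of the open form with Me3SiCHN2 (toluene/MeOH) gives the Z keto methyl ester F13. Reagent-controlled Corey–Bakshi–Shibata reduction ((S)-2-methyl-CBS-oxazaborolidine, catecholborane, toluene, −78 °C; the alkenyl group acting as the large substituent) gives the (10R)-hydroxy ester F14, which lactonises (PPTS, CH2Cl2) to 35.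

**Further compounds**
F1 | step 14 | terminal alkyne (C2≡C3H) from 14 | C#C[C@](CCc1ccoc1[Si](C)(C)C)(C(C)C)O[Si](CC)(CC)CC
F2 | step 14 | lithium acetylide of F1 | [Li]C#C[C@](CCc1ccoc1[Si](C)(C)C)(C(C)C)O[Si](CC)(CC)CC
F3 | step 14 | methyl ynone (C4 ketone) | CC(=O)C#C[C@](CCc1ccoc1[Si](C)(C)C)(C(C)C)O[Si](CC)(CC)CC
F4 | step 14 | (4R) tertiary propargylic alcohol | C=CC[C@@](C)(O)C#C[C@](CCc1ccoc1[Si](C)(C)C)(C(C)C)O[Si](CC)(CC)CC
F5 | step 14 | (2E,4R) allylic alcohol | C=CC[C@@](C)(O)/C=C/[C@](CCc1ccoc1[Si](C)(C)C)(C(C)C)O[Si](CC)(CC)CC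
F6 | step 18 | 5-lithio derivative of 13 | CC[Si](CC)(CC)OC[C@](CCc1cc([Li])oc1[Si](C)(C)C)(C(C)C)O[Si](CC)(CC)CC
F7 | step 18 | hydroxy tosylate from 13 and 24 | CC[Si](CC)(CC)OC[C@](CCc1cc(C[C@](C)(O)COS(=O)(=O)c2ccc(C)cc2)oc1[Si](C)(C)C)(C(C)C)O[Si](CC)(CC)CC
F8 | step 18 | C7–C8 epoxide of the 13 series | CC[Si](CC)(CC)OC[C@](CCc1cc(C[C@]2(C)OC2)oc1[Si](C)(C)C)(C(C)C)O[Si](CC)(CC)CC
F9 | step 18 | C8 vinyl carbinol of the 13 series | CC[Si](CC)(CC)OC[C@](CCc1cc(C[C@](C)(O)C=C)oc1[Si](C)(C)C)(C(C)C)O[Si](CC)(CC)CC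
F10 | step 18 | cross-metathesis product, 6E olefin with C3 sulfone | CC[Si](CC)(CC)OC[C@](CCc1cc(C[C@](C)(O)/C=C/C[C@@](C)(O[Si](CC)(CC)CC)CS(=O)(=O)c2nnnn2-c2ccccc2)oc1[Si](C)(C)C)(C(C)C)O[Si](CC)(CC)CC
F11 | step 18 | C2 primary alcohol | OC[C@](CCc1cc(C[C@](C)(O)/C=C/C[C@@](C)(O[Si](CC)(CC)CC)CS(=O)(=O)c2nnnn2-c2ccccc2)oc1[Si](C)(C)C)(C(C)C)O[Si](CC)(CC)CC
F12 | step 18 | C2 aldehyde with C3 sulfone | O=C[C@](CCc1cc(C[C@](C)(O)/C=C/C[C@@](C)(O[Si](CC)(CC)CC)CS(=O)(=O)c2nnnn2-c2ccccc2)oc1[Si](C)(C)C)(C(C)C)O[Si](CC)(CC)CC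
F13 | step 20 | Z keto methyl ester of 33 | CC(C)[C@]1(O[Si](CC)(CC)CC)/C=C/[C@](C)(O[Si](CC)(CC)CC)C/C=C/[C@@](C)(O)CC(=O)/C=C(/CC1)C(=O)OC
F14 | step 20 | (10R)-hydroxy methyl ester | CC(C)[C@]1(O[Si](CC)(CC)CC)/C=C/[C@](C)(O[Si](CC)(CC)CC)C/C=C/[C@@](C)(O)C[C@@H](O)/C=C(/CC1)C(=O)OC
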